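## Retrosynthetic overview

1. Plakortolide Q ⇐ terminal-alkene peroxy-lactone + (E)-1-phenylbuta-1,3-diene by cross-metathesis at C13=C14. This comes last because the phenyldiene would not survive singlet oxygen.
2. C5–H ⇐ C5–I. The γ-lactone (second ring) ⇐ iodolactonisation of a 1,2-dioxine-3-acetic acid onto C4=C5, run as a catalyst-controlled kinetic resolution that fixes the absolute configuration; C4 follows from C3 through the cis ring fusion.
3. The 1,2-dioxine (first ring) ⇐ [4+2] addition of singlet oxygen to an achiral (3E,5E)-4,6-dimethyl-3,5-dienoic acid, which sets C3/C6 cis from the diene geometry. Peroxide ring first, lactone second, as in the presumed biogenesis.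
4. Diene acid ⇐ methylalumination of dec-1-en-9-yne and Pd coupling with (E)-4-iodopent-3-en-1-ol (from pent-3-yn-1-ol), then oxidation.

Assumption: atoms are numbered as in the plakortolides (C1 lactone carbonyl, C3–C4 ring fusion, C6 quaternary peroxy carbon, C13–C16 diene); racemic 9 is written with the SMILES of the enantiomer that is carried on.

## Route

Step 1
Reactants: 1 8-bromooct-1-ene
Product: 2 dec-1-en-9-yne
Conditions: LiC≡CH·H2NCH2CH2NH2 (1.3 equiv), DMSO, 10 °C → rt
Reagents that add atoms: lithium acetylide–ethylenediamine complex, [Li+].[C-]#C.NCCN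
Why: SN2 alkylation of an acetylide by a primary bromide in DMSO is a standard alkyne synthesis and forms no stereocentre.

Step 2
Reactants: 3 pent-3-yn-1-ol
Product: 5 (E)-4-iodopent-3-en-1-ol, via alkenyl-ZrCp2Cl species 4 (not isolated)
Conditions: Cp2Zr(H)Cl (2.3 equiv), THF, rt → 40 °C; then I2 (1.1 equiv), 0 °C
Reagents that add atoms: iodine, II
Why: Hydrozirconation is a syn addition in which excess Cp2Zr(H)Cl (one equivalent is consumed by the OH) equilibrates the regioisomers so that Zr sits on the methyl-bearing carbon, and iodinolysis of the C–Zr bond with retention gives the (E)-iodide.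

Step 3
Reactants: 2 dec-1-en-9-yne; 5 (E)-4-iodopent-3-en-1-ol
Product: 7 (3E,5E)-4,6-dimethyltetradeca-3,5,13-trien-1-ol, via alkenyl-AlMe2 alane 6 (not isolated)
Conditions: Me3Al (2 equiv), Cp2ZrCl2 (0.25 equiv), CH2Cl2, 0 °C → rt; then 5 (as its Me2Al alkoxide, Me3Al 1 equiv), Pd(PPh3)4 (5 mol%), ZnCl2 (0.2 equiv), THF, rt
Reagents that add atoms: trimethylaluminium, C[Al](C)C
Why: Negishi zirconium-catalysed methylalumination adds Me and Al syn across the terminal alkyne (Me on the internal carbon, the isolated terminal alkene being much less reactive), and Pd/Zn-catalysed Negishi coupling of the alkenylalane with the alkenyl iodide retains both geometries to give the (3E,5E)-diene.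

Step 4
Reactants: 7 (3E,5E)-4,6-dimethyltetradeca-3,5,13-trien-1-ol
Product: 8 (3E,5E)-4,6-dimethyltetradeca-3,5,13-trienoic acid
Conditions: TEMPO (0.2 equiv), PhI(OAc)2 (2.2 equiv), MeCN–H2O (1:1), rt
Reagents that add atoms: water, O
Why: Oxoammonium (TEMPO) oxidation takes the primary alcohol through the aldehyde hydrate to the acid under near-neutral conditions, which should leave the conjugated diene and the β,γ-position of the double bond untouched.

Step 5
Reactants: 8 (3E,5E)-4,6-dimethyltetradeca-3,5,13-trienoic acid
Product: 9 rac-2-[(3R,6S)-4,6-dimethyl-6-(oct-7-en-1-yl)-3,6-dihydro-1,2-dioxin-3-yl]acetic acid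
Conditions: O2, tetraphenylporphyrin (0.5 mol%), hν (white LED), CH2Cl2, −20 °C
Reagents that add atoms: dioxygen, O=O
Why: Singlet oxygen adds suprafacially in a [4+2] cycloaddition to the s-cis diene, so the two inward groups (H on C3, CH3 on C6) end up cis on the 1,2-dioxine and the C3/C6 relative configuration is set in one step as a racemate, the monosubstituted C13=C14 being inert and ene by-products being removed by chromatography.

Step 6
Reactants: 9 rac-2-[(3R,6S)-4,6-dimethyl-6-(oct-7-en-1-yl)-3,6-dihydro-1,2-dioxin-3-yl]acetic acid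
Product: 10 (3R,4S,5R,6S)-3,6-epidioxy-5-iodo-4,6-dimethyltetradec-13-en-4-olide
Conditions: NIS (0.5 equiv), (DHQD)2PHAL (10 mol%), CHCl3–hexane (1:1), −40 °C, dark, to ca. 45% conversion; NaHCO3 wash removes unreacted acid
Reagents that add atoms: N-iodosuccinimide, O=C1CCC(=O)N1I
Why: Proposed new method: 5-exo iodolactonisation can deliver the carboxylate to C4 only on the alkene face that carries its own CH2CO2H arm (cis-fused lactone, C4 set from C3, iodonium opened anti so that I on C5 is trans to the lactone oxygen), so a chiral halenium-transfer catalyst that discriminates alkene faces must discriminate the two enantiomers of 9 and should cyclise the (3R,6S)-acid faster while the (3S,6R)-acid stays behind (the pseudo-enantiomeric (DHQ)2PHAL is used if the sense is the opposite); the closest known chemistry is the cinchona-dimer-catalysed enantioselective halolactonisation of 4-substituted pent-4-enoic acids and the kinetic resolution of racemic unsaturated amides by halocyclisation with the same catalyst, and the uncatalysed iodolactonisation of 1,2-dioxine-3-acetic acids with I2/NaHCO3 is itself established.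

Step 7
Reactants: 10 (3R,4S,5R,6S)-3,6-epidioxy-5-iodo-4,6-dimethyltetradec-13-en-4-olide
Product: 11 (3R,4R,6S)-3,6-epidioxy-4,6-dimethyltetradec-13-en-4-olide
Conditions: Bu3SnH (1.5 equiv, 0.3 M), AIBN (0.1 equiv), PhH, 80 °C
Reagents that add atoms: none
Why: Radical chain dehalogenation replaces the secondary iodine by hydrogen, the concentrated tin hydride trapping the C5 radical faster than it can attack the neighbouring O–O bond, so C5 becomes CH2 and C3, C4 and C6 are untouched.

Step 8
Reactants: 11 (3R,4R,6S)-3,6-epidioxy-4,6-dimethyltetradec-13-en-4-olide; 12 (E)-1-phenylbuta-1,3-diene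
Product: 13 plakortolide Q, (3R,4R,6S,13E,15E)-3,6-epidioxy-4,6-dimethyl-16-phenylhexadeca-13,15-dien-4-olide
Conditions: 12 (4 equiv), second-generation Grubbs catalyst RuCl2(=CHPh)(H2IMes)(PCy3) (5 mol%), CH2Cl2, 40 °C
Reagents that add atoms: none
Why: In this olefin cross-metathesis the ruthenium carbene engages the terminal vinyl group of 12 much faster than its conjugated styrenyl bond, the conjugated (13E,15E)-diene is the thermodynamic product (15E is carried over from 12), and dialkyl peroxides and lactones are tolerated, so no stereocentre is touched.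

## Compound list

1 | 8-bromooct-1-ene | BrCCCCCCC=C | starting material
2 | dec-1-en-9-yne | C#CCCCCCCC=C | intermediate
3 | pent-3-yn-1-ol | CC#CCCO | starting material
4 | (E)-alkenyl-ZrCp2Cl species from 3 (Zr on C4, OH also bound as O–ZrCp2Cl; not isolated) | C/C(=C\CCO[Zr](Cl)(C1C=CC=C1)C1C=CC=C1)[Zr](Cl)(C1C=CC=C1)C1C=CC=C1 | intermediate
5 | (E)-4-iodopent-3-en-1-ol | OCC/C=C(\C)I | intermediate
6 | (E)-(2-methyldeca-1,9-dien-1-yl)dimethylalane (not isolated) | C[Al](C)/C=C(\C)CCCCCCC=C | intermediate
7 | (3E,5E)-4,6-dimethyltetradeca-3,5,13-trien-1-ol | OCC/C=C(\C)/C=C(\C)CCCCCCC=C | intermediate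
8 | (3E,5E)-4,6-dimethyltetradeca-3,5,13-trienoic acid | OC(=O)C/C=C(\C)/C=C(\C)CCCCCCC=C | intermediate
9 | rac-2-[(3R,6S)-4,6-dimethyl-6-(oct-7-en-1-yl)-3,6-dihydro-1,2-dioxin-3-yl]acetic acid (cis racemate; enantiomer carried on is shown) | C[C@]1(CCCCCCC=C)C=C(C)[C@@H](CC(=O)O)OO1 | intermediate
10 | (3R,4S,5R,6S)-3,6-epidioxy-5-iodo-4,6-dimethyltetradec-13-en-4-olide (cis-fused peroxy-lactone, I on C5 trans to the lactone O) | C[C@]1(CCCCCCC=C)[C@H](I)[C@@]2(C)OC(=O)C[C@H]2OO1 | intermediate
11 | (3R,4R,6S)-3,6-epidioxy-4,6-dimethyltetradec-13-en-4-olide | C[C@]1(CCCCCCC=C)C[C@@]2(C)OC(=O)C[C@H]2OO1 | intermediate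
12 | (E)-1-phenylbuta-1,3-diene | C=C/C=C/c1ccccc1 | starting material
13 | plakortolide Q, (3R,4R,6S,13E,15E)-3,6-epidioxy-4,6-dimethyl-16-phenylhexadeca-13,15-dien-4-olide | C[C@]1(CCCCCC/C=C/C=C/c2ccccc2)C[C@@]2(C)OC(=O)C[C@H]2OO1 | target

## Step count and risks

Total steps: 8. Longest linear sequence: 7 steps (1 → 2 → 7 → 8 → 9 → 10 → 11 → 13; the branch 3 → 5 joins at step 3).

The kinetic resolution in step 6 gives at most half of 9 as 10, and the ee of 10 is capped by the selectivity factor (a factor of 20 or more is needed for about 90% ee at 40–45% conversion).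

The three steps most likely to fail:

**Step 5.** On a diene with an inward methyl group, the ene reaction and dioxetane formation can outrun the [4+2] addition. Fallback, from 8 back to 9: replace the pericyclic singlet-oxygen addition by the cation-radical chain oxygenation with ground-state O2, initiated by (4-BrC6H4)3N+ SbCl6− (5 mol%, CH2Cl2, −78 °C). The diene radical cation takes up triplet oxygen and closes to the same 1,2-dioxine. This manifold has no ene channel and is known to turn inward-substituted dienes into endoperoxides. Because it is stepwise, the cis C3/C6 relationship of 9 must be confirmed by NOE. It passes through no new compound (F0).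

**Step 6.** The selectivity factor is unknown, and the basic catalyst could trigger Kornblum–DeLaMare opening at C3–H, although the substrate acid buffers it. Fallback, from 9 back to 10: cyclise racemic 9 without a chiral catalyst (I2, NaHCO3, MeCN–H2O, 0 °C) to the racemic iodolactone F1. Then separate the enantiomers by preparative chromatography on a chiral stationary phase (amylose tris(3,5-dimethylphenylcarbamate)); the (3R,4S,5R,6S) enantiomer is 10.

**Step 8.** The catalyst can also cut the styrenyl C=C of 12 or of the product, and the geometry at C13=C14 rests on thermodynamic control. Fallback, from 11 back to 13: cross-metathesis of 11 with vinylboronic acid pinacol ester (same ruthenium catalyst, CH2Cl2, 40 °C) gives the (E)-alkenylboronate F2. Suzuki–Miyaura coupling of F2 with (E)-β-bromostyrene (Pd(PPh3)4, K3PO4, THF–H2O, rt) then forms the C14–C15 bond with retention of both alkene geometries.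

## Further compounds

F0 | step 5 | none | none
F1 | step 6 | racemic 3,6-epidioxy-5-iodo-4,6-dimethyltetradec-13-en-4-olide (10 and its enantiomer, 1:1) | C[C@]1(CCCCCCC=C)[C@H](I)[C@@]2(C)OC(=O)C[C@H]2OO1.C[C@@]1(CCCCCCC=C)[C@@H](I)[C@]2(C)OC(=O)C[C@@H]2OO1
F2 | step 8 | (3R,4R,6S,13E)-3,6-epidioxy-4,6-dimethyl-14-(4,4,5,5-tetramethyl-1,3,2-dioxaborolan-2-yl)tetradec-13-en-4-olide | C[C@]1(CCCCCC/C=C/B3OC(C)(C)C(C)(C)O3)C[C@@]2(C)OC(=O)C[C@H]2OO1
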